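**Plan**

1. Germacrane numbering is used: ring C1–C10 with C1=C10 (C14H2OAc on C10) and C4=C5 (C15H2OAc on C4), carbinol C6, ring-fusion carbons C7/C8, lactone O on C8, C11(=C13H2)–C12=O. The retrosynthesis cuts C6–C7 last (ten-membered ring), then C7=C11 and the C12–O ester (butenolide), then C9–C10, then C3–C4.
2. Enabling feature: C6(OH)–C7–C11(=C13H2) is a homoallylic alcohol whose allyl part is the α-methylene-γ-lactone ring itself. It is therefore the retron of an aldehyde allylation by a 3-(bromomethyl)but-2-enolide (C13–Br, C7=C11) that already carries the lactone and C8.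
3. Forward: C3–C4 by anti-carbomagnesiation of a butynediol monoether, C14 by alkyne hydroxymethylation, syn-hydrostannation/iodination, C9–C10 by opening (S)-epichlorohydrin, homologation to the C8 vinyl carbinol, acylation and ring-closing metathesis to the butenolide, then Cr(II) closure of the carbocycle.
4. Stereochemistry: C8 from (S)-epichlorohydrin; C7 and C6 both in the key step, relayed from C8; ring-cis C4=C5 from the anti-carbomagnesiation; ring-trans C1=C10 from the syn-hydrostannation.

Key step: step 14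

Remark: the SMILES is read as (6R,7S,8S), with C9 trans to C2 across C1=C10 (CIP Z) and C3 cis to C6 across C4=C5 (CIP E).

**Route**

Step 1
Reactants: 1 but-2-yne-1,4-diol; 2 tert-butyldimethylsilyl chloride
Product: 3 4-[(tert-butyldimethylsilyl)oxy]but-2-yn-1-ol
Conditions: NaH (1.0 equiv), THF, 0 °C → rt; then TBSCl (1.0 equiv), rt
Reagents that add atoms: tert-butyldimethylsilyl chloride, CC(C)(C)[Si](C)(C)Cl
Why: Monosilylation of a symmetrical diol through its monosodium alkoxide should give the mono-TBS ether; no stereocentre is involved.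

Step 2
Reactants: 3 4-[(tert-butyldimethylsilyl)oxy]but-2-yn-1-ol; 4 (4-bromobut-1-yn-1-yl)trimethylsilane
Product: 7 (E)-2-(but-3-yn-1-yl)-4-[(tert-butyldimethylsilyl)oxy]but-2-en-1-ol, via Grignard reagent 5 (not isolated), via silylalkyne 6 (not isolated)
Conditions: 4, Mg, THF, rt; 3, i-PrMgCl (1.0 equiv), THF, 0 °C; then 5 (2 equiv), CuI (10 mol%), 0 °C → rt; aq NH4Cl; then K2CO3, MeOH, rt
Reagents that add atoms: (4-bromobut-1-yn-1-yl)trimethylsilane (as its Grignard reagent), C[Si](C)(C)C#CCCBr
Why: Copper-catalysed anti-carbomagnesiation of a propargylic alkoxide should deliver the alkyl group to the carbon next to CH2O–Mg and magnesium to the distal carbon within a five-membered oxamagnesacycle, so that protonolysis places C3 cis to C6 (ring-cis C4=C5), and K2CO3/MeOH then removes only the C-silyl group.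

Step 3
Reactants: 7 (E)-2-(but-3-yn-1-yl)-4-[(tert-butyldimethylsilyl)oxy]but-2-en-1-ol; 8 paraformaldehyde
Product: 9 (E)-8-[(tert-butyldimethylsilyl)oxy]-6-(hydroxymethyl)oct-6-en-2-yn-1-ol
Conditions: n-BuLi (2.2 equiv), THF, −78 °C; (CH2O)n, −78 °C → rt; aq NH4Cl
Reagents that add atoms: formaldehyde (from paraformaldehyde), C=O
Why: Addition of the alkoxide/acetylide dianion to formaldehyde (alkyne hydroxymethylation) should install C14 as the propargylic alcohol that directs the next step.

Step 4
Reactants: 9 (E)-8-[(tert-butyldimethylsilyl)oxy]-6-(hydroxymethyl)oct-6-en-2-yn-1-ol; 10 tributyltin hydride; 11 iodine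
Product: 13 (2E,6E)-8-[(tert-butyldimethylsilyl)oxy]-6-(hydroxymethyl)-2-iodoocta-2,6-dien-1-ol, via alkenylstannane 12 (not isolated)
Conditions: Bu3SnH (1.2 equiv), PdCl2(PPh3)2 (2 mol%), THF, 0 °C → rt; then I2, CH2Cl2, 0 °C
Reagents that add atoms: iodine, II; tributyltin hydride, CCCC[SnH](CCCC)CCCC (tin only in 12, hydrogen in 13)
Why: Palladium-catalysed syn-hydrostannation of a 2-alkyn-1-ol should place tin on the carbon next to the hydroxymethyl group and hydrogen on C1 on the same side, and iododestannylation with retention should give the iodide trans to C2 (ring-trans C1=C10).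

Step 5
Reactants: 13 (2E,6E)-8-[(tert-butyldimethylsilyl)oxy]-6-(hydroxymethyl)-2-iodoocta-2,6-dien-1-ol; 14 4-methoxybenzyl chloride
Product: 15 (2E,6E)-8-[(tert-butyldimethylsilyl)oxy]-2-iodo-1-[(4-methoxybenzyl)oxy]-6-{[(4-methoxybenzyl)oxy]methyl}octa-2,6-diene
Conditions: NaH, PMBCl, Bu4NI (cat.), DMF, 0 °C → rt
Reagents that add atoms: 4-methoxybenzyl chloride, COc1ccc(CCl)cc1
Why: Williamson etherification should mask both primary allylic hydroxyls as PMB ethers, which tolerate organolithium chemistry and are later removed oxidatively beside the silyl ether.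

Step 6
Reactants: 15 (2E,6E)-bis-PMB alkenyl iodide; 16 (S)-epichlorohydrin
Product: 18 (2S,4Z,8E)-10-[(tert-butyldimethylsilyl)oxy]-1-chloro-4,8-bis{[(4-methoxybenzyl)oxy]methyl}deca-4,8-dien-2-ol, via alkenyllithium 17 (not isolated)
Conditions: t-BuLi (2.0 equiv), Et2O, −78 °C; then 16, BF3·OEt2, −78 °C; aq NH4Cl
Reagents that add atoms: (S)-epichlorohydrin, ClC[C@@H]1CO1
Why: Iodine–lithium exchange with retention of olefin geometry and BF3-promoted opening of the epoxide at its unsubstituted carbon by the alkenyllithium should form C9–C10 and carry the (S) centre of 16 unchanged into C8.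

Step 7
Reactants: 18 (2S,4Z,8E)-chlorohydrin; 19 trimethylsulfonium iodide
Product: 21 (3S,5Z,9E)-11-[(tert-butyldimethylsilyl)oxy]-5,9-bis{[(4-methoxybenzyl)oxy]methyl}undeca-1,5,9-trien-3-ol, via epoxide 20 (not isolated)
Conditions: Me3S+ I− (5 equiv), n-BuLi (4.8 equiv), THF, −20 °C; then 18, −20 °C → rt
Reagents that add atoms: trimethylsulfonium iodide (one CH2), C[S+](C)C.[I-]
Why: Base closes the chlorohydrin to the terminal epoxide, dimethylsulfonium methylide opens it at CH2, and ylide formation with loss of Me2S should give the one-carbon-homologated vinyl carbinol (epoxide-to-allylic-alcohol homologation) without touching C8.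

Step 8
Reactants: 21 (3S,5Z,9E)-bis-PMB vinyl carbinol
Product: 22 (3S,5Z,9E)-11-[(tert-butyldimethylsilyl)oxy]-5,9-bis(hydroxymethyl)undeca-1,5,9-trien-3-ol
Conditions: DDQ (2.5 equiv), CH2Cl2/pH 7 buffer, 0 °C
Reagents that add atoms: none
Why: Oxidative PMB cleavage by DDQ should free both primary allylic alcohols while the TBS ether and the olefins stay intact.

Step 9
Reactants: 22 (3S,5Z,9E)-triol; 23 acetyl chloride
Product: 24 (3S,5Z,9E)-5,9-bis(acetoxymethyl)-11-[(tert-butyldimethylsilyl)oxy]undeca-1,5,9-trien-3-ol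
Conditions: AcCl (2.1 equiv), 2,4,6-collidine, CH2Cl2, −78 °C
Reagents that add atoms: acetyl chloride, CC(Cl)=O
Why: Acetyl chloride with a hindered pyridine base at low temperature acylates primary hydroxyls much faster than the secondary one, which should install both acetates of the target and leave the C8 hydroxyl free.

Step 10
Reactants: 24 (3S,5Z,9E)-diacetate alcohol; 25 2-(bromomethyl)acrylic acid
Product: 26 (3S,5Z,9E)-5,9-bis(acetoxymethyl)-11-[(tert-butyldimethylsilyl)oxy]undeca-1,5,9-trien-3-yl 2-(bromomethyl)acrylate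
Conditions: DCC, DMAP (10 mol%), CH2Cl2, 0 °C
Reagents that add atoms: 2-(bromomethyl)acrylic acid, OC(=O)C(=C)CBr
Why: Steglich esterification should acylate the remaining secondary allylic alcohol with retention at C8 and bring in C11, C12 and C13 together with the allylic bromide.

Step 11
Reactants: 26 2-(bromomethyl)acrylate ester
Product: 27 (S)-3-(bromomethyl)-5-[(2Z,6E)-2,6-bis(acetoxymethyl)-8-[(tert-butyldimethylsilyl)oxy]octa-2,6-dien-1-yl]furan-2(5H)-one
Conditions: Hoveyda–Grubbs II (10 mol%), toluene (5 mM), 80 °C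
Reagents that add atoms: none
Why: Ring-closing metathesis between the vinyl group and the 1,1-disubstituted acrylate, with a phosphine-free catalyst that the allylic bromide cannot quaternise, should close the butenolide with loss of ethylene while the trisubstituted olefins stay inert.

Step 12
Reactants: 27 silyl ether butenolide
Product: 28 (S)-3-(bromomethyl)-5-[(2Z,6E)-2,6-bis(acetoxymethyl)-8-hydroxyocta-2,6-dien-1-yl]furan-2(5H)-one
Conditions: HF (48% aq), MeCN, 0 °C
Reagents that add atoms: none
Why: Acidic fluoride cleaves the primary allylic silyl ether without base, so the acetates, the allylic bromide and the base-labile C8–H centre of the butenolide should survive.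

Step 13
Reactants: 28 allylic alcohol
Product: 29 (S)-3-(bromomethyl)-5-[(2Z,6E)-2,6-bis(acetoxymethyl)-8-oxoocta-2,6-dien-1-yl]furan-2(5H)-one
Conditions: MnO2 (activated, excess), CH2Cl2, rt; used at once
Reagents that add atoms: none
Why: MnO2 oxidises allylic alcohols under neutral heterogeneous conditions, which should give the enal without isomerising C4=C5 or disturbing the bromide.

Step 14
Reactants: 29 bromomethyl butenolide enal
Product: 31 (6R,7S,8S)-14,15-diacetoxy-6-hydroxygermacra-1(10)Z,4E,11(13)-trien-12,8-olide, via allylchromium species 30 (not isolated)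
Conditions: CrCl2 (6 equiv), THF, rt, slow addition of 29 (final 2 mM); pH 7 buffer
Reagents that add atoms: none
Why: Two equivalents of Cr(II) reduce the C13–Br bond to the allylchromium(III) 30, a geometry-locked γ-substituted allyl metal (C8 trans to C13 across C7=C11), which adds through its γ-carbon C7 to the tethered aldehyde in a six-membered Zimmerman–Traxler transition state (Cr–O–C6–C7–C11–C13) and moves the double bond to the exocyclic C11=C13 position. The closest known reactions are the intramolecular Nozaki–Hiyama allylation that closes ten-membered carbocycles from open-chain ω-formyl 2-(bromomethyl)-2-enoates and the intermolecular Barbier allylation of aldehydes with 5-substituted 3-(bromomethyl)butenolides. The ten-membered ring closes by 10-exo-trig attack of C7 on the formyl carbon, with the existing lactone supplying the rigid C7–C8 segment. C7 is set by approach of the aldehyde to the butenolide face opposite the C8–C9 bond, which avoids eclipsing the forming C6–C7 bond with C8–C9 and gives the trans ring fusion; C6 is set by the chair transition state with the alkenyl residue C5 equatorial, which for this E-type allylchromium gives the anti adduct, (6R) from (8S). The step needs γ- over α-attack (the closed transition state; α-attack would require a twelve-membered ring), ring closure over oligomerisation (high dilution, and the ring-cis C4=C5 bond turns the chain back towards C7) and reduction of the bromide only (allylic acetates and the enal should not be reduced by CrCl2 at room temperature on this time scale).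

**Compound list**

1 | but-2-yne-1,4-diol | OCC#CCO | starting material
2 | tert-butyldimethylsilyl chloride | CC(C)(C)[Si](C)(C)Cl | starting material
3 | 4-[(tert-butyldimethylsilyl)oxy]but-2-yn-1-ol | OCC#CCO[Si](C)(C)C(C)(C)C | intermediate
4 | (4-bromobut-1-yn-1-yl)trimethylsilane | C[Si](C)(C)C#CCCBr | starting material
5 | [4-(trimethylsilyl)but-3-yn-1-yl]magnesium bromide | C[Si](C)(C)C#CCC[Mg]Br | intermediate
6 | (E)-4-[(tert-butyldimethylsilyl)oxy]-2-[4-(trimethylsilyl)but-3-yn-1-yl]but-2-en-1-ol | C[Si](C)(C)C#CCC/C(CO)=C\CO[Si](C)(C)C(C)(C)C | intermediate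
7 | (E)-2-(but-3-yn-1-yl)-4-[(tert-butyldimethylsilyl)oxy]but-2-en-1-ol | C#CCC/C(CO)=C\CO[Si](C)(C)C(C)(C)C | intermediate
8 | paraformaldehyde (formaldehyde) | C=O | starting material
9 | (E)-8-[(tert-butyldimethylsilyl)oxy]-6-(hydroxymethyl)oct-6-en-2-yn-1-ol | OCC#CCC/C(CO)=C\CO[Si](C)(C)C(C)(C)C | intermediate
10 | tributyltin hydride | CCCC[SnH](CCCC)CCCC | starting material
11 | iodine | II | starting material
12 | (2E,6E)-8-[(tert-butyldimethylsilyl)oxy]-6-(hydroxymethyl)-2-(tributylstannyl)octa-2,6-dien-1-ol | OC/C([Sn](CCCC)(CCCC)CCCC)=C\CC/C(CO)=C\CO[Si](C)(C)C(C)(C)C | intermediate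
13 | (2E,6E)-8-[(tert-butyldimethylsilyl)oxy]-6-(hydroxymethyl)-2-iodoocta-2,6-dien-1-ol | OC/C(I)=C\CC/C(CO)=C\CO[Si](C)(C)C(C)(C)C | intermediate
14 | 4-methoxybenzyl chloride | COc1ccc(CCl)cc1 | starting material
15 | (2E,6E)-8-[(tert-butyldimethylsilyl)oxy]-2-iodo-1-[(4-methoxybenzyl)oxy]-6-{[(4-methoxybenzyl)oxy]methyl}octa-2,6-diene | COc1ccc(COC/C(I)=C\CC/C(COCc2ccc(OC)cc2)=C\CO[Si](C)(C)C(C)(C)C)cc1 | intermediate
16 | (S)-epichlorohydrin | ClC[C@@H]1CO1 | starting material
17 | alkenyllithium derived from 15 (Li in place of I, geometry retained) | COc1ccc(COC/C([Li])=C\CC/C(COCc2ccc(OC)cc2)=C\CO[Si](C)(C)C(C)(C)C)cc1 | intermediate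
18 | (2S,4Z,8E)-10-[(tert-butyldimethylsilyl)oxy]-1-chloro-4,8-bis{[(4-methoxybenzyl)oxy]methyl}deca-4,8-dien-2-ol | ClC[C@@H](O)C/C(COCc1ccc(OC)cc1)=C/CC/C(COCc1ccc(OC)cc1)=C\CO[Si](C)(C)C(C)(C)C | intermediate
19 | trimethylsulfonium iodide | C[S+](C)C.[I-] | starting material
20 | (S)-2-[(2Z,6E)-8-[(tert-butyldimethylsilyl)oxy]-2,6-bis{[(4-methoxybenzyl)oxy]methyl}octa-2,6-dien-1-yl]oxirane | C1O[C@H]1C/C(COCc2ccc(OC)cc2)=C/CC/C(COCc2ccc(OC)cc2)=C\CO[Si](C)(C)C(C)(C)C | intermediate
21 | (3S,5Z,9E)-11-[(tert-butyldimethylsilyl)oxy]-5,9-bis{[(4-methoxybenzyl)oxy]methyl}undeca-1,5,9-trien-3-ol | C=C[C@@H](O)C/C(COCc1ccc(OC)cc1)=C/CC/C(COCc1ccc(OC)cc1)=C\CO[Si](C)(C)C(C)(C)C | intermediate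
22 | (3S,5Z,9E)-11-[(tert-butyldimethylsilyl)oxy]-5,9-bis(hydroxymethyl)undeca-1,5,9-trien-3-ol | C=C[C@@H](O)C/C(CO)=C/CC/C(CO)=C\CO[Si](C)(C)C(C)(C)C | intermediate
23 | acetyl chloride | CC(Cl)=O | starting material
24 | (3S,5Z,9E)-5,9-bis(acetoxymethyl)-11-[(tert-butyldimethylsilyl)oxy]undeca-1,5,9-trien-3-ol | C=C[C@@H](O)C/C(COC(C)=O)=C/CC/C(COC(C)=O)=C\CO[Si](C)(C)C(C)(C)C | intermediate
25 | 2-(bromomethyl)acrylic acid | OC(=O)C(=C)CBr | starting material
26 | (3S,5Z,9E)-5,9-bis(acetoxymethyl)-11-[(tert-butyldimethylsilyl)oxy]undeca-1,5,9-trien-3-yl 2-(bromomethyl)acrylate | C=C[C@@H](OC(=O)C(=C)CBr)C/C(COC(C)=O)=C/CC/C(COC(C)=O)=C\CO[Si](C)(C)C(C)(C)C | intermediate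
27 | (S)-3-(bromomethyl)-5-[(2Z,6E)-2,6-bis(acetoxymethyl)-8-[(tert-butyldimethylsilyl)oxy]octa-2,6-dien-1-yl]furan-2(5H)-one | BrCC1=C[C@H](C/C(COC(C)=O)=C/CC/C(COC(C)=O)=C\CO[Si](C)(C)C(C)(C)C)OC1=O | intermediate
28 | (S)-3-(bromomethyl)-5-[(2Z,6E)-2,6-bis(acetoxymethyl)-8-hydroxyocta-2,6-dien-1-yl]furan-2(5H)-one | BrCC1=C[C@H](C/C(COC(C)=O)=C/CC/C(COC(C)=O)=C\CO)OC1=O | intermediate
29 | (S)-3-(bromomethyl)-5-[(2Z,6E)-2,6-bis(acetoxymethyl)-8-oxoocta-2,6-dien-1-yl]furan-2(5H)-one | BrCC1=C[C@H](C/C(COC(C)=O)=C/CC/C(COC(C)=O)=C\C=O)OC1=O | intermediate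
30 | allylchromium(III) dichloride derived from 29 (CrCl2 in place of Br) | Cl[Cr](Cl)CC1=C[C@H](C/C(COC(C)=O)=C/CC/C(COC(C)=O)=C\C=O)OC1=O | intermediate
31 | (6R,7S,8S)-14,15-diacetoxy-6-hydroxygermacra-1(10)Z,4E,11(13)-trien-12,8-olide | C=C1C(=O)O[C@H]2C/C(COC(C)=O)=C/CC/C(COC(C)=O)=C\[C@@H](O)[C@H]12 | target

**Step count and risks**

Total step count: 14. Longest linear sequence: 14.

Steps most likely to fail:

1. Step 14. The tether may force the aldehyde to react through a boat-like transition state or one with C5 axial, so that the wrong aldehyde face is attacked and C6 is set wrongly; intermolecular allylation may also compete. Fallback, from 29 to 31: the ring closure is kept and C6 is set afterwards by stereospecific inversion instead of by transition-state control. The C6-epimeric alcohol F1 obtained from 29 under the conditions of step 14 is treated with chloroacetic acid, PPh3 and DIAD (toluene, 0 °C; Mitsunobu inversion, SN2 at C6 because SN2' would have to occur at the fully substituted C4) to give the (6R)-chloroacetate F2. Thiourea and NaHCO3 in ethanol then remove the chloroacetyl group selectively beside the two acetates and give 31.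

2. Step 11. The activated allylic bromide may alkylate the ruthenium alkylidene or its ligands, or ring closure onto the electron-poor 1,1-disubstituted olefin may be too slow, so that the catalyst dies before the butenolide forms. Fallback, from 24 to 29: C13 is carried as a silyl ether and the bromide is made last. Commercial ethyl 2-(hydroxymethyl)acrylate is silylated (TBSCl, imidazole) to ethyl 2-{[(tert-butyldimethylsilyl)oxy]methyl}acrylate F3 and saponified (LiOH) to the acid F4. DCC/DMAP esterification of 24 with F4 gives the ester F5, and ring-closing metathesis (Grubbs II, CH2Cl2, 40 °C) gives the bis-silyl butenolide F6. HF·pyridine removes both silyl groups to give the diol F7. MnO2 oxidises only the electron-rich C6 allylic alcohol, not the hydroxymethyl group on the electron-poor butenolide, and gives the hydroxy enal F8. An Appel reaction (CBr4, PPh3, 0 °C) converts F8 into 29.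

3. Step 6. The 2-lithioallyl ether 17 may lose p-methoxybenzyl oxide by β-elimination to an allene before it meets the epoxide, or BF3 may cleave an ether. Fallback, from 13 to 22: the coupling is run without the PMB groups through a β-oxido alkenyl metal, which has no leaving group. Iodo diol 13 is deprotonated with MeLi (2 equiv) and exchanged with t-BuLi (2 equiv, −78 °C) to the trilithio species F9. Transmetalation with MgBr2·OEt2 and CuI-catalysed opening of 16 at −40 °C gives the chlorohydrin triol F10. Excess dimethylsulfonium methylide (as in step 7) converts F10 directly into triol 22, which also removes steps 5 and 8.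

**Further compounds**

F1 | step 14 | (6S,7S,8S)-14,15-diacetoxy-6-hydroxygermacra-1(10)Z,4E,11(13)-trien-12,8-olide (C6 epimer of 31) | C=C1C(=O)O[C@H]2C/C(COC(C)=O)=C/CC/C(COC(C)=O)=C\[C@H](O)[C@H]12
F2 | step 14 | 6-O-chloroacetyl derivative of 31, (6R,7R,8S) | C=C1C(=O)O[C@H]2C/C(COC(C)=O)=C/CC/C(COC(C)=O)=C\[C@@H](OC(=O)CCl)[C@H]12
F3 | step 11 | ethyl 2-{[(tert-butyldimethylsilyl)oxy]methyl}acrylate | C=C(CO[Si](C)(C)C(C)(C)C)C(=O)OCC
F4 | step 11 | 2-{[(tert-butyldimethylsilyl)oxy]methyl}acrylic acid | C=C(CO[Si](C)(C)C(C)(C)C)C(O)=O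
F5 | step 11 | (3S,5Z,9E)-5,9-bis(acetoxymethyl)-11-[(tert-butyldimethylsilyl)oxy]undeca-1,5,9-trien-3-yl 2-{[(tert-butyldimethylsilyl)oxy]methyl}acrylate | C=C[C@@H](OC(=O)C(=C)CO[Si](C)(C)C(C)(C)C)C/C(COC(C)=O)=C/CC/C(COC(C)=O)=C\CO[Si](C)(C)C(C)(C)C
F6 | step 11 | (S)-3-{[(tert-butyldimethylsilyl)oxy]methyl}-5-[(2Z,6E)-2,6-bis(acetoxymethyl)-8-[(tert-butyldimethylsilyl)oxy]octa-2,6-dien-1-yl]furan-2(5H)-one | CC(C)(C)[Si](C)(C)OCC1=C[C@H](C/C(COC(C)=O)=C/CC/C(COC(C)=O)=C\CO[Si](C)(C)C(C)(C)C)OC1=O
F7 | step 11 | (S)-3-(hydroxymethyl)-5-[(2Z,6E)-2,6-bis(acetoxymethyl)-8-hydroxyocta-2,6-dien-1-yl]furan-2(5H)-one | OCC1=C[C@H](C/C(COC(C)=O)=C/CC/C(COC(C)=O)=C\CO)OC1=O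
F8 | step 11 | (S)-3-(hydroxymethyl)-5-[(2Z,6E)-2,6-bis(acetoxymethyl)-8-oxoocta-2,6-dien-1-yl]furan-2(5H)-one | OCC1=C[C@H](C/C(COC(C)=O)=C/CC/C(COC(C)=O)=C\C=O)OC1=O
F9 | step 6 | trilithio species from 13 (two lithium alkoxides, alkenyllithium in place of the iodide) | [Li]OC/C([Li])=C\CC/C(CO[Li])=C\CO[Si](C)(C)C(C)(C)C
F10 | step 6 | (2S,4Z,8E)-10-[(tert-butyldimethylsilyl)oxy]-1-chloro-4,8-bis(hydroxymethyl)deca-4,8-dien-2-ol | ClC[C@@H](O)C/C(CO)=C/CC/C(CO)=C\CO[Si](C)(C)C(C)(C)C
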